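The constants are invented.

The amounts framed the question: 0.0800 M of partner stood against 0.10 M of starting material, and four other steps also consumed the partner.

starting material 0.10 M; partner 0.0800 M; second substrate 0.100 M; third substrate 0.0200 M; protic impurity 0.0500 M; time 6.0 d

    starting material + partner → target (k1 = 1.13 /M/h)
    second substrate + partner → second product (k2 = 1.14 /M/h)
    third substrate + partner → third product (k3 = 12.3 /M/h)
    partner + protic impurity → quenched reagent (k4 = 3.30 /M/h)
    partner → decomposed reagent (k5 = 0.110 /h)

- the reaction counts as stopped when no species that holds the starting material changes by six tenths of a point or more over the second half of the time
- run time (flask): 6.0 d

1. why nothing more happens at 6.0 d, or that something still does (the partner has run out first / it is still moving / all of the starting material has reacted)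
2. how much of the starting material has reacted by 6.0 d
3. how much target there is at 6.0 d, in percent of the starting material charged

Every rate that consumes partner carries the factor c(partner), so in a ratio of these rates c(partner) cancels, but the other concentrations stay in the ratio and change during the run. As an estimate, I therefore took the partner's share with those concentrations held at their charges: the rate of the target step divided by the summed rates of partner loss, at charged concentrations. This gave 15.1%. The partner's loss constant at the charge was 0.748 /h, so its half-life of 0.927 h was far shorter than 6.0 d, and I expected a still flask at the asked time. The share times c(partner) over c(starting material) gave me 12.1% conversion, with equal target, since no step in the scheme consumes target.

The forecast gave the partner has run out first, with 14.7% conversion and 14.7% target: “all of it to target because nothing consumes the target”.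

The simulation gave the partner has run out first, with 14.7% conversion and 14.7% target, so my figure was lower than the result by 2.6 percentage points. My share of 15.1% held the charged concentrations fixed, whereas the third substrate, the strongest claimant at the start, stood at 17.7% of its charge at the end.

In this flask, the half-life of starting material by the target step, with partner as charged, was 0.32 d, shorter than the run. But in this flask the partner, the limiting reagent, stood at 0.0995% of its charge after 0.600 d and at 0% at the end, while 85% of the starting material remained.

For the neighbour flask with 0.050 M of third substrate, the share came to 10.1%, which gave 8.09% conversion. The computed neighbour gave 10.4% conversion and 10.4% target, again above my reckoning.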